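**Plan** (flavanone numbering: O1, C2, C3, C4, C4a, C5–C8, C8a; ring B primed)
1. Retrosynthesis: the oxygen substituents are adjusted first (C5–OH from OMe, C6–OH and C3′–OH from OBn, C3–OMe from C3–OH, the C3–O bond from an enol ether). Then the C2–C3 bond of ring C is cut, then C3–C4 (acyl–CHN2), O1–C2 (benzyl aryl ether) and C4a–C4 (formyl on ring A).
2. Enabling feature: C2 is a benzylic carbon bonded to O1 and ring B and lies along C3–C4–C4a–C8a–O1–C2, so its C–H bond is doubly activated and within reach of a carbene at C3. C5 carries OMe, not OBn, so that no second C–H bond of this kind exists.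
3. Forward: rings A and B come intact from two benzaldehydes and are joined at O1; the ring A aldehyde becomes a diazomethyl ketone; ring C closes last by C2–C3 bond formation; then C3 is oxygenated and the phenols are released.
4. Stereochemistry: C2 comes from the chiral dirhodium carboxylate in the C–H insertion. C3 comes from substrate control: the enol ether is oxidised anti to ring B, and trans is also the more stable isomer.

Key step: step 9

Remark on the chemistry: the sense of induction for this acceptor-only carbene cannot be predicted safely. Rh2(PTTL)4 (dirhodium tetrakis[N-phthaloyl-tert-leucinate]) would be used as whichever enantiomer proves to be the one that gives the (2S)-flavanone.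
Remark on descriptors: C2 is S in the flavanone and its silyl enol ether and R in all C3-oxygenated compounds. This is only a change of CIP priority at C3; the spatial arrangement at C2 stays the same.

**Step 1**
Reactants: 1 3-hydroxy-4,5-dimethoxybenzaldehyde
Product: 2 3-(benzyloxy)-4,5-dimethoxybenzaldehyde
Conditions: BnBr, K2CO3, DMF, 60 °C
Reagents that add atoms: benzyl bromide, BrCc1ccccc1
Why: Williamson ether synthesis; the phenoxide formed with K2CO3 displaces bromide by SN2, and the aldehyde is inert under these conditions.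

**Step 2**
Reactants: 2 3-(benzyloxy)-4,5-dimethoxybenzaldehyde
Product: 3 [3-(benzyloxy)-4,5-dimethoxyphenyl]methanol
Conditions: NaBH4, MeOH, 0 °C
Reagents that add atoms: none
Why: Borohydride reduction of an aromatic aldehyde to the primary benzylic alcohol is chemoselective and leaves the aryl ethers untouched.

**Step 3**
Reactants: 4 syringaldehyde (4-hydroxy-3,5-dimethoxybenzaldehyde)
Product: 5 4-(benzyloxy)-3,5-dimethoxybenzaldehyde
Conditions: BnBr, K2CO3, DMF, 60 °C
Reagents that add atoms: benzyl bromide, BrCc1ccccc1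
Why: Williamson ether synthesis on the phenoxide flanked by two methoxy groups, a standard protection of syringaldehyde.

**Step 4**
Reactants: 5 4-(benzyloxy)-3,5-dimethoxybenzaldehyde
Product: 7 4-(benzyloxy)-3,5-dimethoxyphenol, via aryl formate 6 (not isolated)
Conditions: mCPBA, CH2Cl2, 0 °C → rt; then K2CO3 (cat.), MeOH, rt
Reagents that add atoms: 3-chloroperoxybenzoic acid, O=C(OO)c1cccc(Cl)c1
Why: Baeyer–Villiger (Dakin-type) oxidation; the electron-rich trialkoxyphenyl group migrates in the Criegee intermediate to give the formate, which methanolysis converts into the phenol.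

**Step 5**
Reactants: 7 4-(benzyloxy)-3,5-dimethoxyphenol
Product: 9 3-(benzyloxy)-6-hydroxy-2,4-dimethoxybenzaldehyde, via ortho-hydroxymethyl phenol 8 (not isolated)
Conditions: MgCl2, Et3N, (CH2O)n, MeCN, reflux; then 1 M HCl
Reagents that add atoms: paraformaldehyde (as formaldehyde), C=O
Why: Magnesium-phenoxide-directed ortho-formylation (Casnati–Skattebøl); the para position is blocked and the two ortho positions are equivalent by symmetry, so only one salicylaldehyde can form, the hydroxymethyl intermediate being oxidised by a second formaldehyde through Oppenauer-type hydride transfer.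

**Step 6**
Reactants: 9 3-(benzyloxy)-6-hydroxy-2,4-dimethoxybenzaldehyde; 3 [3-(benzyloxy)-4,5-dimethoxyphenyl]methanol
Product: 10 3-(benzyloxy)-6-{[3-(benzyloxy)-4,5-dimethoxyphenyl]methoxy}-2,4-dimethoxybenzaldehyde
Conditions: PPh3, DIAD, THF, 0 °C → rt
Reagents that add atoms: none
Why: Mitsunobu etherification; the chelated salicylaldehyde hydroxyl is acidic enough for the betaine and displaces the oxyphosphonium derivative of the primary benzylic alcohol by SN2, which forms the O1–C2 bond without a separate benzyl halide.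

**Step 7**
Reactants: 10 3-(benzyloxy)-6-{[3-(benzyloxy)-4,5-dimethoxyphenyl]methoxy}-2,4-dimethoxybenzaldehyde
Product: 11 3-(benzyloxy)-6-{[3-(benzyloxy)-4,5-dimethoxyphenyl]methoxy}-2,4-dimethoxybenzoic acid
Conditions: NaClO2, NaH2PO4, 2-methylbut-2-ene, t-BuOH/THF/H2O, 0 °C → rt
Reagents that add atoms: sodium chlorite, [Na+].[O-]Cl=O
Why: Pinnick (Lindgren–Kraus) oxidation takes the hindered, electron-rich aldehyde to the acid under buffered conditions, while 2-methylbut-2-ene traps HOCl before it can chlorinate the alkoxyarenes.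

**Step 8**
Reactants: 11 3-(benzyloxy)-6-{[3-(benzyloxy)-4,5-dimethoxyphenyl]methoxy}-2,4-dimethoxybenzoic acid
Product: 13 1-[3-(benzyloxy)-6-{[3-(benzyloxy)-4,5-dimethoxyphenyl]methoxy}-2,4-dimethoxyphenyl]-2-diazoethan-1-one, via acid chloride 12 (not isolated)
Conditions: 1-chloro-N,N,2-trimethylprop-1-en-1-amine, CH2Cl2, 0 °C → rt; then CH2N2 (3 equiv), Et2O, 0 °C
Reagents that add atoms: diazomethane, C=[N+]=[N-]
Why: The neutral Ghosez chloroenamine gives the aroyl chloride without free HCl, which spares the acid-sensitive trialkoxybenzyl ether, and acylation of diazomethane (first stage of the Arndt–Eistert sequence) with excess reagent as HCl trap gives the diazomethyl ketone; the aroyl chloride has no α-hydrogen, so no ketene can form.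

**Step 9**
Reactants: 13 1-[3-(benzyloxy)-6-{[3-(benzyloxy)-4,5-dimethoxyphenyl]methoxy}-2,4-dimethoxyphenyl]-2-diazoethan-1-one
Product: 14 (2S)-6-(benzyloxy)-2-[3-(benzyloxy)-4,5-dimethoxyphenyl]-5,7-dimethoxychroman-4-one
Conditions: enantiopure Rh2(PTTL)4 (2 mol %), CH2Cl2, −20 → 0 °C, slow addition of 13
Reagents that add atoms: none
Why: The dirhodium tetracarboxylate expels N2 from 13 to give an electrophilic rhodium-bound carbene at C3, which inserts through a concerted, asynchronous three-centre transition state into a benzylic C–H bond of the C8a–O–CH2 group and releases the catalyst. The closest known reaction type is the chroman-4-one synthesis by intramolecular C–H insertion of ortho-alkoxyaryl diazomethyl ketones next to the ether oxygen with chiral dirhodium carboxylates. Ring C closes as a six-membered ring by 1,6-insertion, C2–C3 being the bond formed across the C4–C4a–C8a–O1 tether. The new stereocentre C2 is catalyst-controlled: the N-phthaloyl-tert-leucinate ligand sphere differentiates the two enantiotopic benzylic hydrogens, and the (2S) product already has the spatial arrangement of C2 in the target. Chemoselectivity is needed against oxonium ylide formation with [1,2]-benzyl shift, insertion into the C5 methoxy group and carbene dimerisation. The substrate secures it because the C2–H bonds are secondary, activated by both the ether oxygen and the electron-rich ring B and held close by the planar ortho-acyl aryl ether, whereas the methoxy C–H bonds are primary and the aryl ether oxygens are poor ylide donors; slow addition keeps the diazo concentration low.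

**Step 10**
Reactants: 14 (2S)-6-(benzyloxy)-2-[3-(benzyloxy)-4,5-dimethoxyphenyl]-5,7-dimethoxychroman-4-one
Product: 15 (2S)-6-(benzyloxy)-2-[3-(benzyloxy)-4,5-dimethoxyphenyl]-5,7-dimethoxy-4-[(trimethylsilyl)oxy]-2H-chromene
Conditions: TMSOTf, Et3N, CH2Cl2, 0 °C
Reagents that add atoms: trimethylsilyl trifluoromethanesulfonate, C[Si](C)(C)OS(=O)(=O)C(F)(F)F
Why: Soft enolisation; O-silylation of the carbonyl followed by deprotonation at C3 gives the only possible enol ether (C4a bears no hydrogen) without a free enolate that could expel the C8a phenoxide and open ring C, so C2 is not touched.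

**Step 11**
Reactants: 15 (2S)-6-(benzyloxy)-2-[3-(benzyloxy)-4,5-dimethoxyphenyl]-5,7-dimethoxy-4-[(trimethylsilyl)oxy]-2H-chromene
Product: 17 (2R,3R)-6-(benzyloxy)-2-[3-(benzyloxy)-4,5-dimethoxyphenyl]-3-hydroxy-5,7-dimethoxychroman-4-one, via silyloxy epoxide 16 (not isolated)
Conditions: dimethyldioxirane, acetone/CH2Cl2, −78 → 0 °C; then 1 M HCl, THF, 0 °C
Reagents that add atoms: dimethyldioxirane, CC1(C)OO1
Why: Rubottom oxidation; the dioxirane epoxidises the electron-rich enol ether on the face opposite the C2 aryl group and acid opening of the silyloxy epoxide gives the 2,3-trans ketol, so C3 is set (R) by substrate control, trans also being the thermodynamically preferred isomer.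

**Step 12**
Reactants: 17 (2R,3R)-6-(benzyloxy)-2-[3-(benzyloxy)-4,5-dimethoxyphenyl]-3-hydroxy-5,7-dimethoxychroman-4-one
Product: 18 (2R,3R)-6-(benzyloxy)-2-[3-(benzyloxy)-4,5-dimethoxyphenyl]-3,5,7-trimethoxychroman-4-one
Conditions: Me3OBF4, 1,8-bis(dimethylamino)naphthalene, 4 Å MS, CH2Cl2, 0 °C → rt
Reagents that add atoms: trimethyloxonium tetrafluoroborate, C[O+](C)C.F[B-](F)(F)F
Why: O-Alkylation with Meerwein's salt and a non-nucleophilic proton scavenger methylates the secondary hydroxyl under non-basic, non-oxidising conditions, so enolisation at C3, β-elimination and dehydrogenation to the flavonol are not triggered.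

**Step 13**
Reactants: 18 (2R,3R)-6-(benzyloxy)-2-[3-(benzyloxy)-4,5-dimethoxyphenyl]-3,5,7-trimethoxychroman-4-one
Product: 19 (2R,3R)-6-hydroxy-2-(3-hydroxy-4,5-dimethoxyphenyl)-3,5,7-trimethoxychroman-4-one
Conditions: H2 (1 atm), 10% Pd/C, EtOAc/MeOH, rt
Reagents that add atoms: none
Why: Catalytic hydrogenolysis cleaves both aryl benzyl ethers much faster than the cyclic benzylic C2–O1 bond or the hindered, electron-rich aryl ketone, as is usual for benzyl-protected flavanonols.

**Step 14**
Reactants: 19 (2R,3R)-6-hydroxy-2-(3-hydroxy-4,5-dimethoxyphenyl)-3,5,7-trimethoxychroman-4-one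
Product: 20 (2R,3R)-5,6-dihydroxy-2-(3-hydroxy-4,5-dimethoxyphenyl)-3,7-dimethoxychroman-4-one
Conditions: BCl3 (4 equiv), CH2Cl2, −78 → 0 °C; then MeOH, aq. NaHCO3
Reagents that add atoms: none
Why: Chelation-controlled Lewis acid demethylation; boron bound to the C4 carbonyl forms a six-membered chelate with the peri C5 oxygen and chloride removes that methyl group selectively, the other methyl ethers lacking this activation at low temperature.

**Compound list**
1 | 3-hydroxy-4,5-dimethoxybenzaldehyde | COc1cc(C=O)cc(O)c1OC | starting material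
2 | 3-(benzyloxy)-4,5-dimethoxybenzaldehyde | COc1cc(C=O)cc(OCc2ccccc2)c1OC | intermediate
3 | [3-(benzyloxy)-4,5-dimethoxyphenyl]methanol | COc1cc(CO)cc(OCc2ccccc2)c1OC | intermediate
4 | syringaldehyde (4-hydroxy-3,5-dimethoxybenzaldehyde) | COc1cc(C=O)cc(OC)c1O | starting material
5 | 4-(benzyloxy)-3,5-dimethoxybenzaldehyde | COc1cc(C=O)cc(OC)c1OCc1ccccc1 | intermediate
6 | 4-(benzyloxy)-3,5-dimethoxyphenyl formate | COc1cc(OC=O)cc(OC)c1OCc1ccccc1 | intermediate (not isolated)
7 | 4-(benzyloxy)-3,5-dimethoxyphenol | COc1cc(O)cc(OC)c1OCc1ccccc1 | intermediate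
8 | 4-(benzyloxy)-2-(hydroxymethyl)-3,5-dimethoxyphenol | COc1cc(O)c(CO)c(OC)c1OCc1ccccc1 | intermediate (not isolated)
9 | 3-(benzyloxy)-6-hydroxy-2,4-dimethoxybenzaldehyde | COc1cc(O)c(C=O)c(OC)c1OCc1ccccc1 | intermediate
10 | 3-(benzyloxy)-6-{[3-(benzyloxy)-4,5-dimethoxyphenyl]methoxy}-2,4-dimethoxybenzaldehyde | COc1cc(OCc2cc(OCc3ccccc3)c(OC)c(OC)c2)c(C=O)c(OC)c1OCc1ccccc1 | intermediate
11 | 3-(benzyloxy)-6-{[3-(benzyloxy)-4,5-dimethoxyphenyl]methoxy}-2,4-dimethoxybenzoic acid | COc1cc(OCc2cc(OCc3ccccc3)c(OC)c(OC)c2)c(C(=O)O)c(OC)c1OCc1ccccc1 | intermediate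
12 | 3-(benzyloxy)-6-{[3-(benzyloxy)-4,5-dimethoxyphenyl]methoxy}-2,4-dimethoxybenzoyl chloride | COc1cc(OCc2cc(OCc3ccccc3)c(OC)c(OC)c2)c(C(=O)Cl)c(OC)c1OCc1ccccc1 | intermediate (not isolated)
13 | 1-[3-(benzyloxy)-6-{[3-(benzyloxy)-4,5-dimethoxyphenyl]methoxy}-2,4-dimethoxyphenyl]-2-diazoethan-1-one | COc1cc(OCc2cc(OCc3ccccc3)c(OC)c(OC)c2)c(C(=O)C=[N+]=[N-])c(OC)c1OCc1ccccc1 | intermediate
14 | (2S)-6-(benzyloxy)-2-[3-(benzyloxy)-4,5-dimethoxyphenyl]-5,7-dimethoxychroman-4-one | COc1cc2c(c(OC)c1OCc1ccccc1)C(=O)C[C@@H](c1cc(OCc3ccccc3)c(OC)c(OC)c1)O2 | intermediate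
15 | (2S)-6-(benzyloxy)-2-[3-(benzyloxy)-4,5-dimethoxyphenyl]-5,7-dimethoxy-4-[(trimethylsilyl)oxy]-2H-chromene | COc1cc2c(c(OC)c1OCc1ccccc1)C(O[Si](C)(C)C)=C[C@@H](c1cc(OCc3ccccc3)c(OC)c(OC)c1)O2 | intermediate
16 | (2R,3R,4R)-6-(benzyloxy)-2-[3-(benzyloxy)-4,5-dimethoxyphenyl]-3,4-epoxy-5,7-dimethoxy-4-[(trimethylsilyl)oxy]chromane, oxirane oxygen anti to ring B | COc1cc2c(c(OC)c1OCc1ccccc1)[C@]4(O[Si](C)(C)C)O[C@@H]4[C@@H](c1cc(OCc3ccccc3)c(OC)c(OC)c1)O2 | intermediate (not isolated)
17 | (2R,3R)-6-(benzyloxy)-2-[3-(benzyloxy)-4,5-dimethoxyphenyl]-3-hydroxy-5,7-dimethoxychroman-4-one | COc1cc2c(c(OC)c1OCc1ccccc1)C(=O)[C@H](O)[C@@H](c1cc(OCc3ccccc3)c(OC)c(OC)c1)O2 | intermediate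
18 | (2R,3R)-6-(benzyloxy)-2-[3-(benzyloxy)-4,5-dimethoxyphenyl]-3,5,7-trimethoxychroman-4-one | COc1cc2c(c(OC)c1OCc1ccccc1)C(=O)[C@H](OC)[C@@H](c1cc(OCc3ccccc3)c(OC)c(OC)c1)O2 | intermediate
19 | (2R,3R)-6-hydroxy-2-(3-hydroxy-4,5-dimethoxyphenyl)-3,5,7-trimethoxychroman-4-one | COc1cc2c(c(OC)c1O)C(=O)[C@H](OC)[C@@H](c1cc(O)c(OC)c(OC)c1)O2 | intermediate
20 | (2R,3R)-5,6-dihydroxy-2-(3-hydroxy-4,5-dimethoxyphenyl)-3,7-dimethoxychroman-4-one | COc1cc2c(c(O)c1O)C(=O)[C@H](OC)[C@@H](c1cc(O)c(OC)c(OC)c1)O2 | target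

**Totals**
Total step count: 14. Longest linear sequence: 12 steps (steps 3–14, from syringaldehyde 4 to 20); the ring B branch (steps 1–2) joins at step 6.

**Steps most likely to fail**

Step 9. The acceptor-only carbene is very reactive and its transition state is early, so the chiral carboxylate may discriminate poorly between the two enantiotopic benzylic hydrogens and give the flavanone with insufficient enantiomeric purity. The fallback sets out from 13 and comes back at 14. The insertion would be run with achiral Rh2(OAc)4 in CH2Cl2 to give racemic 6-(benzyloxy)-2-[3-(benzyloxy)-4,5-dimethoxyphenyl]-5,7-dimethoxychroman-4-one F1. This would then be resolved kinetically by asymmetric transfer hydrogenation, a reaction known for racemic flavanones (Cp*RhCl[(R,R)-TsDPEN] or its antipode, chosen so that the (2R)-ketone reacts faster; HCO2H/Et3N, EtOAc). The (2R)-ketone should be reduced to the cis alcohol (2R,4R)-6-(benzyloxy)-2-[3-(benzyloxy)-4,5-dimethoxyphenyl]-5,7-dimethoxychroman-4-ol F2, while the unreduced (2S)-ketone 14 is separated and carried on.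

Step 14. Further methyl groups may be lost: boron bound to the free C6 or C3′ phenoxide can deliver chloride to the neighbouring 7- or 4′-methoxy group, and a C4=O/3-OMe chelate can expose the 3-methoxy group. The fallback sets out from 19 and comes back at 20. Both phenols would first be masked (Ac2O, pyridine, CH2Cl2) as (2R,3R)-6-acetoxy-2-(3-acetoxy-4,5-dimethoxyphenyl)-3,5,7-trimethoxychroman-4-one F3, so that no aryloxyboron species can form next to a methoxy group. The peri methyl ether would then be cleaved with BCl3 (CH2Cl2, −78 → 0 °C) to give (2R,3R)-6-acetoxy-2-(3-acetoxy-4,5-dimethoxyphenyl)-5-hydroxy-3,7-dimethoxychroman-4-one F4. Acid-catalysed methanolysis of the two aryl acetates (HCl in MeOH, rt) should then give 20.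

Step 10. Enolisation toward C3 places electron density β to the C8a phenoxide; ring C may open to the 2′-hydroxychalcone (retro-oxa-Michael), and reclosure would erode the C2 configuration. The fallback sets out from 14, avoids any enol or enolate, and comes back at 17. NaBH4 (MeOH/THF, 0 °C) should give the cis alcohol (2S,4S)-6-(benzyloxy)-2-[3-(benzyloxy)-4,5-dimethoxyphenyl]-5,7-dimethoxychroman-4-ol F5. Acid-catalysed dehydration (p-TsOH, toluene, 60 °C) should give the flav-3-ene (2S)-6-(benzyloxy)-2-[3-(benzyloxy)-4,5-dimethoxyphenyl]-5,7-dimethoxy-2H-chromene F6. Dihydroxylation anti to ring B (OsO4 cat., NMO, acetone/H2O) should give the 2,3-trans-3,4-cis diol (2R,3S,4S)-6-(benzyloxy)-2-[3-(benzyloxy)-4,5-dimethoxyphenyl]-5,7-dimethoxychromane-3,4-diol F7. Selective oxidation of the benzylic C4 hydroxyl with MnO2 (CH2Cl2, rt) should then give 17.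

**Further compounds**
F1 | step 9 | racemic 6-(benzyloxy)-2-[3-(benzyloxy)-4,5-dimethoxyphenyl]-5,7-dimethoxychroman-4-one | COc1cc2c(c(OC)c1OCc1ccccc1)C(=O)CC(c1cc(OCc3ccccc3)c(OC)c(OC)c1)O2
F2 | step 9 | (2R,4R)-6-(benzyloxy)-2-[3-(benzyloxy)-4,5-dimethoxyphenyl]-5,7-dimethoxychroman-4-ol | COc1cc2c(c(OC)c1OCc1ccccc1)[C@H](O)C[C@H](c1cc(OCc3ccccc3)c(OC)c(OC)c1)O2
F3 | step 14 | (2R,3R)-6-acetoxy-2-(3-acetoxy-4,5-dimethoxyphenyl)-3,5,7-trimethoxychroman-4-one | COc1cc2c(c(OC)c1OC(C)=O)C(=O)[C@H](OC)[C@@H](c1cc(OC(C)=O)c(OC)c(OC)c1)O2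
F4 | step 14 | (2R,3R)-6-acetoxy-2-(3-acetoxy-4,5-dimethoxyphenyl)-5-hydroxy-3,7-dimethoxychroman-4-one | COc1cc2c(c(O)c1OC(C)=O)C(=O)[C@H](OC)[C@@H](c1cc(OC(C)=O)c(OC)c(OC)c1)O2
F5 | step 10 | (2S,4S)-6-(benzyloxy)-2-[3-(benzyloxy)-4,5-dimethoxyphenyl]-5,7-dimethoxychroman-4-ol | COc1cc2c(c(OC)c1OCc1ccccc1)[C@@H](O)C[C@@H](c1cc(OCc3ccccc3)c(OC)c(OC)c1)O2
F6 | step 10 | (2S)-6-(benzyloxy)-2-[3-(benzyloxy)-4,5-dimethoxyphenyl]-5,7-dimethoxy-2H-chromene | COc1cc2c(c(OC)c1OCc1ccccc1)C=C[C@@H](c1cc(OCc3ccccc3)c(OC)c(OC)c1)O2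
F7 | step 10 | (2R,3S,4S)-6-(benzyloxy)-2-[3-(benzyloxy)-4,5-dimethoxyphenyl]-5,7-dimethoxychromane-3,4-diol | COc1cc2c(c(OC)c1OCc1ccccc1)[C@H](O)[C@H](O)[C@@H](c1cc(OCc3ccccc3)c(OC)c(OC)c1)O2
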